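**Slow start.** Slowness is side product's visible handicap. In the amber run it gains 7.9% in the first 10.0 s, then 14 percentage points in the next 10.0 s, a lag (an induction period). Yet target reads 0.8% at 10.0 s in that run, so any crossing there where side product overtakes target lies before the first reading.

| setting | amber | red | flask |
|---|---|---|---|
| starting material | 1.3 M | 1.3 M | 1.3 M |
| partner | 1.04 M | 1.04 M | 1.04 M |
| protic impurity | 0.20 M | 0.29 M | 0.390 M |
| remark | run made earlier | run made earlier |  |
| time |  |  | 2.5 min |

| run | time / s | side product / % | target / % |
|---|---|---|---|
| amber | 10.0 | 7.9 | 0.8 |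
| amber | 20.0 | 22.2 | 2.8 |
| amber | 30.0 | 36.7 | 2.7 |
| amber | 50.0 | 56.3 | 4.9 |
| amber | 60.0 | 62.5 | 4.5 |
| amber | 90.0 | 75.0 | 5.1 |
| red | 10.0 | 8.2 | 0.3 |
| red | 20.0 | 23.0 | 2.5 |
| red | 30.0 | 37.5 | 1.8 |
| red | 50.0 | 57.5 | 2.3 |
| red | 60.0 | 64.2 | 3.0 |
| red | 90.0 | 77.0 | 4.6 |

(scatter of a reading: 1 percentage point)

- a reading or a percentage of target counts all its forms, free or not

- ratio of side product to target at 5.0 s
- ratio of side product to target at 2.5 min
- which of side product and target there is more of at 2.5 min

**Turned round.** What would target need in order to lead this flask at 2.5 min? The mean target reading at 60.0 s and 90.0 s, over amber and red, is 4.30%, and this target share is what I carry. I pool the two runs: their means differ by 1 point, against a scatter of 1 point per reading.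

Suppose target stays at that share and the rest of the charge ends as side product. Its gap to that end shrinks from 32.4% to 19.7% between those times, a time constant of 60.5 s. That puts side product at 88.4% by 2.5 min, a ratio of 20.6. To lead with the two summing to the same total, target would need over 46.3%, which is 10.8 times its share. So I say side product leads. At 5.0 s, before any reading, I commit to a ratio below that late one, with side product still in its lag.

**The check.** The forecast gives 20 at 5.0 s, 25 at 2.5 min and side product ahead, with the words “Nothing in the data suggests a late takeover by target”. The flask gives 2.89 at 5.0 s and 19.5 at 2.5 min, with side product ahead, 86.7% against 4.44%.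

    starting material → target (k = 0.00200 s⁻¹)
    intermediate B → side product (k = 0.0950 s⁻¹)
    starting material → intermediate A (k = 0.0160 s⁻¹)
    partner + protic impurity → quenched reagent (k = 0.0160 M⁻¹ s⁻¹)
    intermediate A → intermediate B (k = 0.0150 s⁻¹)
    starting material → intermediate B (k = 0.0270 s⁻¹)
    partner + target ⇌ idle adduct, settled at all times (K = 0.970 M⁻¹)
    intermediate A → decomposed reagent (k = 0.00180 s⁻¹)

**Second flask.** Taking the loss of starting material to intermediate B out of this flask's run drops the ratio at 2.5 min from 19.5 to 5.32, so that direct path is the largest single effect on side product's lead. A neighbour flask holds 0.98 M of protic impurity, all else as in the recipe; the target share puts its target at 4.30% by 2.5 min. Computed, it holds 4.44% at 2.5 min, with ratio 19.5.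

The runs are calculated with constants of no real substance; noise was put on by code.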